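The readings come from a simulation for substances that don't exist, and the scatter is random.

Every reading here is a percent of the two substrates together, so each substrate starts at half of the scale, and you double a reading to get the fraction of that substrate left.

| flask | left-handed substrate | right-handed substrate | gas | free catalyst | added ligand | remark | time |
|---|---|---|---|---|---|---|---|
| alpha | 0.33 M | 0.33 M | 30 mM (held) | 4.7 mol% | 56 mM | run made earlier |  |
| zeta | 0.33 M | 0.33 M | 30 mM (held) | 7 mol% | 56 mM | run made earlier |  |
| delta | 0.33 M | 0.33 M | 30 mM (held) | 9.3 mol% | 110 mM | run made earlier |  |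
| flask | 0.33 M | 0.33 M | 30 mM (held) | 9.3 mol% | 56 mM |  | 4.0 h |

| run | time / h | left-handed substrate / % | right-handed substrate / % |
|---|---|---|---|
| alpha | 0.200 | 49.0 | 49.9 |
| alpha | 0.667 | 45.8 | 49.1 |
| alpha | 1.00 | 44.2 | 49.1 |
| alpha | 2.00 | 39.0 | 49.7 |
| alpha | 2.50 | 37.4 | 48.7 |
| alpha | 3.00 | 35.3 | 47.2 |
| zeta | 0.200 | 48.2 | 49.8 |
| zeta | 0.667 | 44.8 | 49.0 |
| zeta | 1.00 | 42.2 | 49.2 |
| zeta | 2.00 | 37.0 | 47.9 |
| zeta | 2.50 | 35.4 | 48.2 |
| zeta | 3.00 | 32.6 | 46.8 |
| delta | 0.250 | 48.0 | 50.0 |
| delta | 0.500 | 45.3 | 49.3 |
| delta | 0.833 | 43.8 | 49.8 |
| delta | 1.50 | 39.6 | 48.7 |
| delta | 3.00 | 31.5 | 48.2 |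

(standard deviation of a reading: 0.5 percentage points)

- free catalyst is single-handed; left-handed substrate and right-handed substrate are mirror images of each other, charged as a racemate, each of them at the stated concentration
- at the start none of the gas is in solution
- an excess is below zero if the other one leads

- part of the left-handed substrate and right-handed substrate charged together that has reacted at 4.0 h
- excess of left-handed product over right-handed product in the product at 4.0 h
- excess of right-handed substrate over left-handed substrate among what is left of the two at 4.0 h

Suppose one catalyst and one gas serve both substrates, each substrate with its own constant. Then whatever slows one slows the other by the same factor, and the logarithms of the two fractions left keep a fixed ratio however the rate wanders. Summing those logarithms over the last readings of alpha, zeta and delta, to weaken the scatter, I read 7.72, and this selectivity factor, the logarithm of the fraction of left-handed substrate left over that of the right-handed, is what you carry to the flask.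

In the first instants the two substrates stand equal, so the flask's product should show a left-handed excess of 77.1%. In the middle the pace falls: delta loses 4.7 percentage points of left-handed substrate in its first 0.500 h, but 8.1 points over the later 1.50 h, a slower loss per hour. For the end I start from delta's reading at 3.00 h, since delta has the flask's catalyst, and subtract the drop of 4.4 points that zeta shows over its last hour of readings. That leaves 27.1% of left-handed substrate, and the factor then gives 46.2% of right-handed. My reckoning is therefore c 26.7%, eP 71.5% and eS 26.1%.

The forecast differs: 27.2%, 76% and 28.6%, with the “right-handed substrate reacts about ten times slower”, where my factor reads 7.72.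

What ran in the flask was this:

    coupling partner + free catalyst + left-handed substrate → free catalyst + left-handed product (k = 13.0 L² mol⁻² min⁻¹)
    coupling partner + free catalyst + right-handed substrate → free catalyst + right-handed product (k = 1.70 L² mol⁻² min⁻¹)
    free catalyst + added ligand ⇌ idle complex (K = 11.0 L mol⁻¹, k = 0.570 L mol⁻¹ min⁻¹)
    gas ⇌ coupling partner, rate k4*(csat - [coupling partner]) (kL = 0.130 min⁻¹)
    2 free catalyst → spent catalyst (k = 0.600 L mol⁻¹ min⁻¹)

The flask gives 24.4%, 71.9% and 23.2%, with its left-handed substrate at 29.0%, above my 27.1%. Of its charge, 58% of the left-handed substrate remains, less than the 93% of the right-handed, and the carried factor turns that 58% into 93.2%. The neighbour with 3.7 mol% of free catalyst keeps 70% of its left-handed substrate, which the factor turns into 95.5% of right-handed, and that neighbour holds 95%.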